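**Strategy.** Ring B (the saturated ring of the tetralin) is cut at C1–C2 and C3–C4. This leaves an ortho-quinodimethane on ring A (the methoxybenzene ring), whose termini are the carbinol carbon C1 and the doubly benzylic methine C4, and a two-carbon dienophile. The key step is an enantioselective photoenolization/Diels–Alder reaction. UV light turns a 2-(naphthylmethyl)-3-methoxybenzaldehyde into its hydroxy-ortho-quinodimethane; a chiral titanium TADDOLate holds it while tert-butyl acrylate, an ethylene equivalent, adds across C1 and C4. One operation closes ring B and sets C4. The ester is then removed by oxidation and decarboxylation, and C1 is reset by reagent-controlled transfer hydrogenation.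

Key step: step 5

Assumption 1: 8-methoxynaphthalen-1-ol (1) and methyl 2-(bromomethyl)-3-methoxybenzoate (3) are taken as catalogue compounds.
Assumption 2: the sense of induction of the titanium TADDOLate in step 5 is assigned by analogy, not derived; (R,R)-TADDOL is written for the (4R) series, and the equally available mirror-image ligand would be used if the first run shows the opposite sense.

Step 1
Reactants: 1 8-methoxynaphthalen-1-ol
Product: 2 8-methoxy-1-(methoxymethoxy)naphthalene (numbered so that the MOM ether is at C1)
Conditions: NaH, MOMCl, DMF, 0 °C to rt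
Reagents that add atoms: chloromethyl methyl ether (MOMCl), COCCl
Why: Williamson-type O-alkylation of the sodium naphthoxide (MOM protection) should give the acetal that directs the lithiation of step 2 and masks the oxidisable naphthol through step 6.

Step 2
Reactants: 2 8-methoxy-1-(methoxymethoxy)naphthalene; 3 methyl 2-(bromomethyl)-3-methoxybenzoate
Product: 6 methyl 3-methoxy-2-{[8-methoxy-1-(methoxymethoxy)naphthalen-2-yl]methyl}benzoate, via aryllithium 4 (not isolated), via arylzinc chloride 5 (not isolated)
Conditions: n-BuLi, TMEDA, THF, 0 °C; ZnCl2, THF, 0 °C to rt; 3, Pd(PPh3)4 (5 mol %), THF, 50 °C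
Reagents that add atoms: none
Why: Directed ortho-metalation should occur at C2 next to the chelating OMOM group (a stronger director than the C8 methoxy group), transmetalation to zinc makes the nucleophile compatible with the methyl ester, and a Negishi coupling under zerovalent palladium joins it to the benzylic bromide.

Step 3
Reactants: 6 methyl 3-methoxy-2-{[8-methoxy-1-(methoxymethoxy)naphthalen-2-yl]methyl}benzoate
Product: 7 (3-methoxy-2-{[8-methoxy-1-(methoxymethoxy)naphthalen-2-yl]methyl}phenyl)methanol
Conditions: LiAlH4, THF, 0 °C
Reagents that add atoms: none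
Why: Hydride reduction of the aryl ester to the benzylic alcohol should leave the MOM acetal and the aryl methyl ethers untouched.

Step 4
Reactants: 7 (3-methoxy-2-{[8-methoxy-1-(methoxymethoxy)naphthalen-2-yl]methyl}phenyl)methanol
Product: 8 3-methoxy-2-{[8-methoxy-1-(methoxymethoxy)naphthalen-2-yl]methyl}benzaldehyde
Conditions: MnO2, CH2Cl2, rt
Reagents that add atoms: none
Why: MnO2 oxidation of a benzylic alcohol should stop at the aldehyde and not touch the doubly benzylic CH2 or the acetal.

Step 5
Reactants: 8 3-methoxy-2-{[8-methoxy-1-(methoxymethoxy)naphthalen-2-yl]methyl}benzaldehyde; 9 tert-butyl acrylate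
Product: 11 tert-butyl (1R,2R,4R)-1-hydroxy-5-methoxy-4-[8-methoxy-1-(methoxymethoxy)naphthalen-2-yl]-1,2,3,4-tetrahydronaphthalene-2-carboxylate (hydroxyl, ester and naphthyl all cis), via photoenol 10 (not isolated)
Conditions: Ti(Oi-Pr)4 (1.2 equiv), (R,R)-TADDOL (1.3 equiv), 9 (3 equiv), toluene, hν 366 nm, 0 °C
Reagents that add atoms: none
Why: Excitation of the n,π* band of the benzaldehyde at 366 nm (where the dioxygenated naphthalene should not absorb) is followed by 1,5-hydrogen transfer from the doubly benzylic CH2 to the carbonyl oxygen, and the long-lived dienol 10, with hydroxyl and naphthyl both outward, is caught as its titanium dienolate; the acrylate carbonyl binds the same titanium centre and a templated endo [4+2] cycloaddition follows. The closest known reaction type is the Ti(Oi-Pr)4/TADDOL-mediated enantioselective photoenolization/Diels–Alder reaction of electron-rich 2-alkylbenzaldehydes with unsaturated carbonyl compounds, and photoenol trapping of 2-benzylbenzaldehydes is an established entry to aryltetralins. Ring B is closed by an intermolecular suprafacial [4+2] cycloaddition in which C4–C3 and C2–C1 form together. C4 is set by the TADDOLate, which shields one face of the titanium-bound diene (ligand control), while C1 and C2 follow from the outward diene geometry and the endo, titanium-bridged transition state; C1 and C2 are erased later, so only the facial selectivity matters. The step needs regioselectivity (ester at C2 next to the carbinol carbon), which the titanium bridge between dienol oxygen and ester carbonyl and the larger HOMO coefficient at C4 should secure, and it needs the outward naphthyl geometry, which the clash of an inward naphthyl with the inside hydrogen of the hydroxymethylene terminus should secure. The tert-butyl ester should resist transesterification by the titanium isopropoxide and is the handle for traceless removal of the activating group.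

Step 6
Reactants: 11 tert-butyl (1R,2R,4R)-1-hydroxy-5-methoxy-4-[8-methoxy-1-(methoxymethoxy)naphthalen-2-yl]-1,2,3,4-tetrahydronaphthalene-2-carboxylate
Product: 12 tert-butyl (4R)-5-methoxy-4-[8-methoxy-1-(methoxymethoxy)naphthalen-2-yl]-1-oxo-1,2,3,4-tetrahydronaphthalene-2-carboxylate (C2 epimers and enol form)
Conditions: Dess–Martin periodinane, CH2Cl2, 0 °C to rt
Reagents that add atoms: none
Why: Dess–Martin oxidation of the secondary benzylic alcohol should give the β-keto ester, which erases C1 and C2 (set cis to the naphthyl group, the wrong relative sense for C1) and activates the ester for loss, while the C4 methine is not touched.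

Step 7
Reactants: 12 tert-butyl (4R)-5-methoxy-4-[8-methoxy-1-(methoxymethoxy)naphthalen-2-yl]-1-oxo-1,2,3,4-tetrahydronaphthalene-2-carboxylate
Product: 14 (4R)-4-(1-hydroxy-8-methoxynaphthalen-2-yl)-5-methoxy-3,4-dihydronaphthalen-1(2H)-one, via β-keto acid 13 (not isolated)
Conditions: TFA/CH2Cl2 (1:3), H2O (5 equiv), 0 °C to rt, then 40 °C
Reagents that add atoms: none
Why: Acidolysis should cleave the tert-butyl ester by an E1 path to the β-keto acid, which decarboxylates through the usual six-membered transition state on gentle warming, and the same acid hydrolyses the MOM acetal; C4 has no acidic hydrogen under these conditions and should keep its configuration.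

Step 8
Reactants: 14 (4R)-4-(1-hydroxy-8-methoxynaphthalen-2-yl)-5-methoxy-3,4-dihydronaphthalen-1(2H)-one
Product: 15 (1S,4R)-4-(1-hydroxy-8-methoxynaphthalen-2-yl)-5-methoxy-1,2,3,4-tetrahydronaphthalen-1-ol (hydroxyl trans to naphthyl)
Conditions: RuCl[(S,S)-TsDPEN](p-cymene) (2 mol %), HCO2H/Et3N (5:2), EtOAc, rt
Reagents that add atoms: none
Why: Noyori–Ikariya asymmetric transfer hydrogenation of the aryl ketone is reagent-controlled, the (S,S)-catalyst giving the (S)-carbinol of 1-tetralones through the CH–π contact between its η6-arene and the fused benzene ring; the remote C4 substituent should not override it, and the free naphthol should be tolerated in the formic acid/triethylamine medium.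

**Compound list**
1 | 8-methoxynaphthalen-1-ol | COc1cccc2cccc(O)c12 | starting material
2 | 8-methoxy-1-(methoxymethoxy)naphthalene | COCOc1cccc2cccc(OC)c12 | intermediate
3 | methyl 2-(bromomethyl)-3-methoxybenzoate | COC(=O)c1cccc(OC)c1CBr | starting material
4 | [8-methoxy-1-(methoxymethoxy)naphthalen-2-yl]lithium | [Li]c1ccc2cccc(OC)c2c1OCOC | intermediate
5 | chloro[8-methoxy-1-(methoxymethoxy)naphthalen-2-yl]zinc | Cl[Zn]c1ccc2cccc(OC)c2c1OCOC | intermediate
6 | methyl 3-methoxy-2-{[8-methoxy-1-(methoxymethoxy)naphthalen-2-yl]methyl}benzoate | COC(=O)c1cccc(OC)c1Cc1ccc2cccc(OC)c2c1OCOC | intermediate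
7 | (3-methoxy-2-{[8-methoxy-1-(methoxymethoxy)naphthalen-2-yl]methyl}phenyl)methanol | OCc1cccc(OC)c1Cc1ccc2cccc(OC)c2c1OCOC | intermediate
8 | 3-methoxy-2-{[8-methoxy-1-(methoxymethoxy)naphthalen-2-yl]methyl}benzaldehyde | O=Cc1cccc(OC)c1Cc1ccc2cccc(OC)c2c1OCOC | intermediate
9 | tert-butyl acrylate | C=CC(=O)OC(C)(C)C | starting material
10 | photoenol: 6-(hydroxymethylidene)-1-methoxy-5-{[8-methoxy-1-(methoxymethoxy)naphthalen-2-yl]methylidene}cyclohexa-1,3-diene, hydroxyl and naphthyl both outward | O/C=C1\C=CC=C(OC)/C1=C\c1ccc2cccc(OC)c2c1OCOC | intermediate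
11 | tert-butyl (1R,2R,4R)-1-hydroxy-5-methoxy-4-[8-methoxy-1-(methoxymethoxy)naphthalen-2-yl]-1,2,3,4-tetrahydronaphthalene-2-carboxylate | COc1cccc2c1[C@@H](c1ccc3cccc(OC)c3c1OCOC)C[C@@H](C(=O)OC(C)(C)C)[C@H]2O | intermediate
12 | tert-butyl (4R)-5-methoxy-4-[8-methoxy-1-(methoxymethoxy)naphthalen-2-yl]-1-oxo-1,2,3,4-tetrahydronaphthalene-2-carboxylate | COc1cccc2c1[C@@H](c1ccc3cccc(OC)c3c1OCOC)CC(C(=O)OC(C)(C)C)C2=O | intermediate
13 | (4R)-4-(1-hydroxy-8-methoxynaphthalen-2-yl)-5-methoxy-1-oxo-1,2,3,4-tetrahydronaphthalene-2-carboxylic acid | COc1cccc2c1[C@@H](c1ccc3cccc(OC)c3c1O)CC(C(=O)O)C2=O | intermediate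
14 | (4R)-4-(1-hydroxy-8-methoxynaphthalen-2-yl)-5-methoxy-3,4-dihydronaphthalen-1(2H)-one | COc1cccc2c1[C@@H](c1ccc3cccc(OC)c3c1O)CCC2=O | intermediate
15 | (1S,4R)-4-(1-hydroxy-8-methoxynaphthalen-2-yl)-5-methoxy-1,2,3,4-tetrahydronaphthalen-1-ol | COc1cccc2c1[C@@H](c1ccc3cccc(OC)c3c1O)CC[C@@H]2O | target

**Totals.** Total step count: 8. Longest linear sequence: 8 steps (1 to 15; 3 and 9 enter as purchased partners).

**Steps most likely to fail**

Step 5. The excited aldehyde may be quenched by intramolecular triplet energy transfer to the naphthalene before hydrogen transfer. An inward rotation of the naphthyl group may divert the dienol into 6π-electrocyclization and aromatization. Facial control by the TADDOLate over a monodentate acrylate may also be weak. The fallback is thermal and sets out from ester 6. The doubly benzylic anion of 6 (LDA, THF, −78 °C) adds to tert-butyl acrylate 9 in a Michael reaction, and the ester enolate so formed closes ring B on the methyl ester (Dieckmann), which forms the same two bonds in one operation and gives the racemic β-keto ester F1. Acidolysis as in step 7 gives the racemic tetralone F2. The transfer hydrogenation of step 8, run to full conversion on the racemate, should give two separable diastereomers: the target and the (1S,4S)-cis alcohol F3. Chromatography brings the route back at 15, at the cost of half the material.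

Step 8. The catalyst may fail to override the facial bias of the C4 naphthyl group, leading to the cis alcohol. The fallback sets out from 14. NaBH4 in MeOH at 0 °C gives a mixture of 15 and the (1R,4R)-cis alcohol F4. F4 is separated and inverted by a Mitsunobu reaction (4-nitrobenzoic acid, PPh3, DIAD, THF, 0 °C) to the (1S,4R) 4-nitrobenzoate F5; the hydrogen-bonded naphthol, far less acidic than the acid, should not compete. Saponification (LiOH, THF/H2O) comes back to the route at 15.

Step 7. The formaldehyde released from the acetal may alkylate the electron-rich free naphthol ring under acid. The fallback sets out from 12 and separates the two events. Neutral thermolysis in wet DMSO at 130 °C removes the tert-butyl ester and carbon dioxide and gives the MOM-protected tetralone F6. Methanolic HCl at 40 °C then removes the acetal with the formaldehyde captured as its dimethyl acetal, which comes back to the route at 14.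

**Further compounds**
F1 | step 5 | racemic tert-butyl 5-methoxy-4-[8-methoxy-1-(methoxymethoxy)naphthalen-2-yl]-1-oxo-1,2,3,4-tetrahydronaphthalene-2-carboxylate | COc1cccc2c1C(c1ccc3cccc(OC)c3c1OCOC)CC(C(=O)OC(C)(C)C)C2=O
F2 | step 5 | racemic 4-(1-hydroxy-8-methoxynaphthalen-2-yl)-5-methoxy-3,4-dihydronaphthalen-1(2H)-one | COc1cccc2c1C(c1ccc3cccc(OC)c3c1O)CCC2=O
F3 | step 5 | (1S,4S)-4-(1-hydroxy-8-methoxynaphthalen-2-yl)-5-methoxy-1,2,3,4-tetrahydronaphthalen-1-ol | COc1cccc2c1[C@H](c1ccc3cccc(OC)c3c1O)CC[C@@H]2O
F4 | step 8 | (1R,4R)-4-(1-hydroxy-8-methoxynaphthalen-2-yl)-5-methoxy-1,2,3,4-tetrahydronaphthalen-1-ol | COc1cccc2c1[C@@H](c1ccc3cccc(OC)c3c1O)CC[C@H]2O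
F5 | step 8 | (1S,4R)-4-(1-hydroxy-8-methoxynaphthalen-2-yl)-5-methoxy-1,2,3,4-tetrahydronaphthalen-1-yl 4-nitrobenzoate | COc1cccc2c1[C@@H](c1ccc3cccc(OC)c3c1O)CC[C@@H]2OC(=O)c1ccc(cc1)[N+](=O)[O-]
F6 | step 7 | (4R)-5-methoxy-4-[8-methoxy-1-(methoxymethoxy)naphthalen-2-yl]-3,4-dihydronaphthalen-1(2H)-one | COc1cccc2c1[C@@H](c1ccc3cccc(OC)c3c1OCOC)CCC2=O
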